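The C4=C5 tetrasubstituted alkene of ring A (eudesmane numbering: C4 bears the vinylic methyl, C5 is the ring-fusion carbon) lies next to the C3 oxygen, so the target is a reduced and acylated 4-en-3-one. Everything rests on closing ring A late, by an intramolecular aldol condensation in which the C4 enolate of an ethyl ketone side chain attacks the C5 ketone of ring B; one operation forms the C4–C5 bond, the alkene and the decalin. The precursor is a monocyclic 1,5-diketone whose ring B already holds C7, C8 and quaternary C10, all derived from one purchased stereocentre; an alkyne at C7 is the latent acrylate.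

Key step: step 6

Remark: compound 1 is taken as a purchasable chiral building block; positions are cited in eudesmane numbering (ring A: C1–C5 and C10; ring B: C5–C10; C11–C13 acrylate carbons; C14 methyl on C10; C15 methyl on C4).

Step 1
Reactants: 1 (4R)-4-{[tert-butyl(dimethyl)silyl]oxy}cyclohex-2-en-1-one
Product: 3 (4R)-4-{[tert-butyl(dimethyl)silyl]oxy}-6-methylcyclohex-2-en-1-one (C6 epimers), via lithium enolate 2 (not isolated)
Conditions: LiN(iPr)2, THF, −78 °C; then MeI, −78 → −20 °C
Reagents that add atoms: iodomethane, CI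
Why: Kinetic α′-deprotonation gives the cross-conjugated enolate, which is methylated by SN2 (enolate alkylation); the new centre (future C10) forms as an epimer mixture, which is of no consequence because it becomes quaternary in step 5.

Step 2
Reactants: 3 (4R)-4-{[tert-butyl(dimethyl)silyl]oxy}-6-methylcyclohex-2-en-1-one
Product: 4 (4R)-4-hydroxy-6-methylcyclohex-2-en-1-one (C6 epimers)
Conditions: 48% aq. HF, MeCN, 0 °C → rt
Reagents that add atoms: none
Why: Acidic fluoride desilylation should free the hydroxyl without exposing the base-sensitive γ-hydroxy enone to base; the C8 stereocentre is untouched.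

Step 3
Reactants: 4 (4R)-4-hydroxy-6-methylcyclohex-2-en-1-one; 5 ethynyl(trimethyl)silane
Product: 7 (3R,4R)-4-hydroxy-6-methyl-3-[(trimethylsilyl)ethynyl]cyclohexan-1-one (3,4-cis; C6 epimers), via alkynylalane 6 (not isolated)
Conditions: 5, AlMe3, Et3N (cat.), toluene, rt; then 4, 0 °C → rt; aq. KNaC4H4O6
Reagents that add atoms: none
Why: The hydroxyl forms an aluminium alkoxide that hands the alkynyl group to the neighbouring β-carbon through a five-membered transition state (hydroxyl-directed conjugate alkynylation with an alkynylalane), so C7 should be set cis to the C8 oxygen.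

Step 4
Reactants: 7 (3R,4R)-4-hydroxy-6-methyl-3-[(trimethylsilyl)ethynyl]cyclohexan-1-one; 8 (1R)-1-phenylethan-1-amine
Product: 9 (1R,2R)-5-methyl-4-{[(1R)-1-phenylethyl]imino}-2-[(trimethylsilyl)ethynyl]cyclohexan-1-ol (C5 epimers)
Conditions: toluene, TsOH·H2O (cat.), 4 Å molecular sieves, 80 °C
Reagents that add atoms: none
Why: Acid-catalysed imine formation with removal of water; the imine equilibrates with the more substituted secondary enamine that step 5 needs, and C7 and C8 are not affected.

Step 5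
Reactants: 9 (1R,2R)-5-methyl-4-{[(1R)-1-phenylethyl]imino}-2-[(trimethylsilyl)ethynyl]cyclohexan-1-ol; 10 pent-1-en-3-one
Product: 12 (2R,4R,5R)-4-hydroxy-2-methyl-2-(3-oxopentyl)-5-[(trimethylsilyl)ethynyl]cyclohexan-1-one, via Michael adduct imine 11 (not isolated)
Conditions: 10, THF, rt; then 10% aq. AcOH, rt
Reagents that add atoms: water, O
Why: Aza-ene-type Michael addition of the more substituted secondary enamine to the vinyl ketone (chiral-imine Michael addition) should be regioselective for C10; the quaternary centre is set by axial attack on the α-face, anti to the C7 and C8 substituents and reinforced by the (R)-auxiliary, and hydrolysis returns the ketone.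

Step 6
Reactants: 12 (2R,4R,5R)-4-hydroxy-2-methyl-2-(3-oxopentyl)-5-[(trimethylsilyl)ethynyl]cyclohexan-1-one
Product: 15 (4aR,6R,7R)-7-ethynyl-6-hydroxy-1,4a-dimethyl-4,4a,5,6,7,8-hexahydronaphthalen-2(3H)-one, via desilylated diketone 13 (not isolated), via ketol 14 (not isolated)
Conditions: KOH, MeOH, rt → 60 °C
Reagents that add atoms: none
Why: Methanolic base first cleaves the alkynyl C–Si bond (13), then forms the C4 enolate of the ethyl ketone, which adds to the C5 ring ketone to give ketol 14, and E1cB loss of water should deliver the conjugated tetrasubstituted C4=C5 enone. This is the intramolecular aldol condensation that completes a Robinson annulation. Ring A is closed in a 6-(enolendo)-exo-trig mode. No stereocentre remains at C4 or C5, and C7, C8 and C10 cannot epimerise (no acidifying group on C7 or C8, no hydrogen on C10). The step needs regioselectivity among the aldol pairings: attack of C2 on C5 would give a four-membered ring, and attack of C6 on C3 gives only a bridged ketol that cannot dehydrate and reverts, so irreversible dehydration funnels the material to 15.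

Step 7
Reactants: 15 (4aR,6R,7R)-7-ethynyl-6-hydroxy-1,4a-dimethyl-4,4a,5,6,7,8-hexahydronaphthalen-2(3H)-one
Product: 16 (2R,3R,8aR)-3-ethynyl-5,8a-dimethyl-6-oxo-1,2,3,4,6,7,8,8a-octahydronaphthalen-2-yl acetate
Conditions: Ac2O, pyridine, DMAP (cat.), CH2Cl2, rt
Reagents that add atoms: acetic anhydride, CC(=O)OC(C)=O
Why: DMAP-catalysed acetylation of the axial secondary alcohol installs the C8 acetate and blocks the hydroxyl so that no lactone can form in the carbonylation.

Step 8
Reactants: 16 (2R,3R,8aR)-3-ethynyl-5,8a-dimethyl-6-oxo-1,2,3,4,6,7,8,8a-octahydronaphthalen-2-yl acetate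
Product: 17 methyl 2-[(2R,3R,4aR)-3-acetoxy-4a,8-dimethyl-7-oxo-1,2,3,4,4a,5,6,7-octahydronaphthalen-2-yl]prop-2-enoate
Conditions: Pd(OAc)2 (cat.), 2-pyridyldiphenylphosphine, MeSO3H (cat.), CO (20 bar), MeOH, 45 °C
Reagents that add atoms: carbon monoxide, [C-]#[O+]; methanol, CO
Why: Markovnikov hydromethoxycarbonylation of the terminal alkyne (palladium-catalysed alkyne alkoxycarbonylation) places the ester on the internal carbon and should give the 2-substituted acrylate directly, with no stereocentre touched.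

Step 9
Reactants: 17 methyl 2-[(2R,3R,4aR)-3-acetoxy-4a,8-dimethyl-7-oxo-1,2,3,4,4a,5,6,7-octahydronaphthalen-2-yl]prop-2-enoate
Product: 18 methyl 2-[(2R,3R,4aR,7S)-3-acetoxy-7-hydroxy-4a,8-dimethyl-1,2,3,4,4a,5,6,7-octahydronaphthalen-2-yl]prop-2-enoate
Conditions: NaBH4, CeCl3·7H2O, MeOH, −78 → −40 °C
Reagents that add atoms: none
Why: Luche 1,2-reduction of the enone; axial hydride delivery to C3 from the α-face should give the pseudo-equatorial 3β (3S) allylic alcohol, as with steroidal 4-en-3-ones, while the acrylate and acetate are left alone.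

Step 10
Reactants: 18 methyl 2-[(2R,3R,4aR,7S)-3-acetoxy-7-hydroxy-4a,8-dimethyl-1,2,3,4,4a,5,6,7-octahydronaphthalen-2-yl]prop-2-enoate; 19 (2E)-3-methylpent-2-enoic acid
Product: 20 methyl 2-[(2R,3R,4aR,7S)-3-acetoxy-4a,8-dimethyl-7-{[(2E)-3-methylpent-2-enoyl]oxy}-1,2,3,4,4a,5,6,7-octahydronaphthalen-2-yl]prop-2-enoate
Conditions: DCC, DMAP (cat.), CH2Cl2, 0 °C → rt
Reagents that add atoms: none
Why: Steglich esterification acylates the allylic alcohol at oxygen under neutral conditions, which should preserve the C3 configuration and the (E)-geometry of the acid.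

Compound list
1 | (4R)-4-{[tert-butyl(dimethyl)silyl]oxy}cyclohex-2-en-1-one | C1=CC(=O)CC[C@H]1O[Si](C)(C)C(C)(C)C | starting material
2 | lithium (4R)-4-{[tert-butyl(dimethyl)silyl]oxy}cyclohexa-1,5-dien-1-olate | [Li+].[O-]C1=CC[C@@H](O[Si](C)(C)C(C)(C)C)C=C1 | intermediate
3 | (4R)-4-{[tert-butyl(dimethyl)silyl]oxy}-6-methylcyclohex-2-en-1-one (C6 epimers) | C1=CC(=O)C(C)C[C@H]1O[Si](C)(C)C(C)(C)C | intermediate
4 | (4R)-4-hydroxy-6-methylcyclohex-2-en-1-one (C6 epimers) | C1=CC(=O)C(C)C[C@H]1O | intermediate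
5 | ethynyl(trimethyl)silane | C#C[Si](C)(C)C | starting material
6 | dimethyl[(trimethylsilyl)ethynyl]alane | C[Al](C)C#C[Si](C)(C)C | intermediate
7 | (3R,4R)-4-hydroxy-6-methyl-3-[(trimethylsilyl)ethynyl]cyclohexan-1-one (3,4-cis; C6 epimers) | C[Si](C)(C)C#C[C@H]1CC(=O)C(C)C[C@H]1O | intermediate
8 | (1R)-1-phenylethan-1-amine | C[C@@H](N)c1ccccc1 | starting material
9 | (1R,2R)-5-methyl-4-{[(1R)-1-phenylethyl]imino}-2-[(trimethylsilyl)ethynyl]cyclohexan-1-ol (C5 epimers) | C[Si](C)(C)C#C[C@H]1CC(=N[C@H](C)c2ccccc2)C(C)C[C@H]1O | intermediate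
10 | pent-1-en-3-one | C=CC(=O)CC | starting material
11 | ring-carbonyl N-[(1R)-1-phenylethyl]imine of diketone 12 (Michael adduct imine) | C[Si](C)(C)C#C[C@H]1CC(=N[C@H](C)c2ccccc2)[C@](C)(CCC(=O)CC)C[C@H]1O | intermediate
12 | (2R,4R,5R)-4-hydroxy-2-methyl-2-(3-oxopentyl)-5-[(trimethylsilyl)ethynyl]cyclohexan-1-one | C[Si](C)(C)C#C[C@H]1CC(=O)[C@](C)(CCC(=O)CC)C[C@H]1O | intermediate
13 | (2R,4R,5R)-5-ethynyl-4-hydroxy-2-methyl-2-(3-oxopentyl)cyclohexan-1-one | C#C[C@H]1CC(=O)[C@](C)(CCC(=O)CC)C[C@H]1O | intermediate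
14 | (4aR,6R,7R)-7-ethynyl-6,8a-dihydroxy-1,4a-dimethyloctahydronaphthalen-2(1H)-one (C1 and C8a not assigned) | C#C[C@H]1CC2(O)C(C)C(=O)CC[C@]2(C)C[C@H]1O | intermediate
15 | (4aR,6R,7R)-7-ethynyl-6-hydroxy-1,4a-dimethyl-4,4a,5,6,7,8-hexahydronaphthalen-2(3H)-one | C#C[C@H]1CC2=C(C)C(=O)CC[C@]2(C)C[C@H]1O | intermediate
16 | (2R,3R,8aR)-3-ethynyl-5,8a-dimethyl-6-oxo-1,2,3,4,6,7,8,8a-octahydronaphthalen-2-yl acetate | C#C[C@H]1CC2=C(C)C(=O)CC[C@]2(C)C[C@H]1OC(C)=O | intermediate
17 | methyl 2-[(2R,3R,4aR)-3-acetoxy-4a,8-dimethyl-7-oxo-1,2,3,4,4a,5,6,7-octahydronaphthalen-2-yl]prop-2-enoate | C=C(C(=O)OC)[C@H]1CC2=C(C)C(=O)CC[C@]2(C)C[C@H]1OC(C)=O | intermediate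
18 | methyl 2-[(2R,3R,4aR,7S)-3-acetoxy-7-hydroxy-4a,8-dimethyl-1,2,3,4,4a,5,6,7-octahydronaphthalen-2-yl]prop-2-enoate | C=C(C(=O)OC)[C@H]1CC2=C(C)[C@@H](O)CC[C@]2(C)C[C@H]1OC(C)=O | intermediate
19 | (2E)-3-methylpent-2-enoic acid | CC/C(C)=C/C(=O)O | starting material
20 | methyl 2-[(2R,3R,4aR,7S)-3-acetoxy-4a,8-dimethyl-7-{[(2E)-3-methylpent-2-enoyl]oxy}-1,2,3,4,4a,5,6,7-octahydronaphthalen-2-yl]prop-2-enoate | C=C(C(=O)OC)[C@H]1CC2=C(C)[C@@H](OC(=O)/C=C(\C)CC)CC[C@]2(C)C[C@H]1OC(C)=O | target

Total step count: 10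
Longest linear sequence: 10 steps (1 → 20)

Steps most likely to fail

Step 8. The hydropalladation/CO insertion may lose regiocontrol and give the linear enoate, or the acidic methanol may slowly cleave the acetate. The fallback sets out from 16 and replaces the one-step carbonylation by a halide route: Markovnikov hydroiodination of the alkyne (NaI, Me3SiCl, H2O, MeCN, rt) should give (2R,3S,8aR)-3-(1-iodoethenyl)-5,8a-dimethyl-6-oxo-1,2,3,4,6,7,8,8a-octahydronaphthalen-2-yl acetate F1. Methoxycarbonylation of this alkenyl iodide (Pd(PPh3)4, CO 1 atm, MeOH, Et3N, DMF, 50 °C) comes back to the route at 17.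

Step 3. Alkynyl transfer may compete with 1,2-addition to the carbonyl, or delivery may not be fully intramolecular, which would erode the cis relationship between C7 and C8. The fallback sets out from 4 and replaces directed delivery by steric control between two inversions:
- Mitsunobu reaction with chloroacetic acid (PPh3, DIAD, THF) should give the inverted ester (1S)-5-methyl-4-oxocyclohex-2-en-1-yl chloroacetate F2.
- Conjugate alkynylation anti to the ester (BrZnC≡CSiMe3 made from 5, tBuMe2SiOTf, Et2O, −40 °C; dilute aq. HCl) should give (1S,2R)-5-methyl-4-oxo-2-[(trimethylsilyl)ethynyl]cyclohexyl chloroacetate F3.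
- Thiourea (NaHCO3, EtOH, 50 °C) removes the chloroacetyl group without touching the silylalkyne and should give (3R,4S)-4-hydroxy-6-methyl-3-[(trimethylsilyl)ethynyl]cyclohexan-1-one F4.
- A second Mitsunobu reaction with chloroacetic acid inverts C8 to (1R,2R)-5-methyl-4-oxo-2-[(trimethylsilyl)ethynyl]cyclohexyl chloroacetate F5.
- Thiourea cleavage then comes back to the route at 7.

Step 5. The aza-ene addition may be slow with the hindered enamine, the vinyl ketone may polymerise, or facial and regiochemical control at C10 may be incomplete. The fallback sets out from 7, bypasses 9 and 11, and relies on substrate control alone: thermodynamic silylation (Me3SiCl, NaI, Et3N, MeCN) should give (4R,5R)-2-methyl-1,4-bis(trimethylsilyloxy)-5-[(trimethylsilyl)ethynyl]cyclohex-1-ene F6. Its Mukaiyama–Michael addition to 10 (TiCl4, CH2Cl2, −78 °C; aqueous acidic work-up, which also frees the hydroxyl) comes back to the route at 12.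

Further compounds
F1 | step 8 | (2R,3S,8aR)-3-(1-iodoethenyl)-5,8a-dimethyl-6-oxo-1,2,3,4,6,7,8,8a-octahydronaphthalen-2-yl acetate | C=C(I)[C@H]1CC2=C(C)C(=O)CC[C@]2(C)C[C@H]1OC(C)=O
F2 | step 3 | (1S)-5-methyl-4-oxocyclohex-2-en-1-yl chloroacetate (C5 epimers) | C1=CC(=O)C(C)C[C@@H]1OC(=O)CCl
F3 | step 3 | (1S,2R)-5-methyl-4-oxo-2-[(trimethylsilyl)ethynyl]cyclohexyl chloroacetate (1,2-trans; C5 epimers) | C[Si](C)(C)C#C[C@H]1CC(=O)C(C)C[C@@H]1OC(=O)CCl
F4 | step 3 | (3R,4S)-4-hydroxy-6-methyl-3-[(trimethylsilyl)ethynyl]cyclohexan-1-one (3,4-trans; C6 epimers) | C[Si](C)(C)C#C[C@H]1CC(=O)C(C)C[C@@H]1O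
F5 | step 3 | (1R,2R)-5-methyl-4-oxo-2-[(trimethylsilyl)ethynyl]cyclohexyl chloroacetate (1,2-cis; C5 epimers) | C[Si](C)(C)C#C[C@H]1CC(=O)C(C)C[C@H]1OC(=O)CCl
F6 | step 5 | (4R,5R)-2-methyl-1,4-bis(trimethylsilyloxy)-5-[(trimethylsilyl)ethynyl]cyclohex-1-ene | C[Si](C)(C)C#C[C@H]1CC(O[Si](C)(C)C)=C(C)C[C@H]1O[Si](C)(C)C
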